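## Analysis of the target

Target 17 is a 2,3-dihydro-1,4-benzodioxine: a benzene ring (ring A) fused to a 1,4-dioxane, numbered here O1, C2, C3, O4, C4a, C5 to C8, C8a, with O1 on the aryl-bearing carbon. C2 carries a 3,4-dihydroxy-5-methoxyphenyl group (ring B), C3 a hydroxymethyl group, C5 a methoxy group next to O4, and C7 (para to O4) an (E)-3-oxoprop-1-enyl chain. C2 and C3 are the only stereocentres. Both are R, which places the aryl and hydroxymethyl groups trans on the dioxane ring; this is also the more stable arrangement. The sensitive groups are the electron-rich catechol (air, base), the enal (nucleophiles, hydride, hydrogenation) and the benzylic aryl ether C2–O1, which can ionise under acid because ring B is a strong donor. Three things make the synthesis hard. The two dioxane oxygens are not equivalent (O4 sits next to the methoxy-bearing C5, O1 next to C8–H), so any union of a catechol with a three-carbon unit has a regiochemical problem. The two adjacent oxygen-bearing stereocentres must be set in absolute terms. The protecting groups must finally release a catechol beside an enal. The plan rests on the C2–C3 bond: it links a carbinol-type carbon bearing ring B (C2) to a carbon bearing O4 and the CH2OH carbon (C3) in a threo relationship, which is the pattern of a syn aldol between an aryloxyacetyl unit (O4–C3–C=O) and a ring-B benzaldehyde.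

## Retrosynthetic reasoning

The enal of 17 is the most reactive group, so its C=C bond is cut first in the backward direction. This leads to the aryl aldehyde 16 and a two-carbon Wittig homologation as the last forward step. Cutting here keeps hydride, hot base and acid away from the enal. The forward reaction has to give the E alkene and stop after one homologation.

The aldehyde 16 is traced to the fully masked benzodioxane 15. The four masks (dioxolane on the ring-A aldehyde, two MOM ethers on the catechol, one silyl ether on the primary alcohol) are all acid-labile, so one operation removes them. They are chosen to survive a boron aldol, a hydride reduction and carbonate at 110 °C.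

In 15 the aryl ether bond O1–C8a is cut, which gives the open-chain bromo alcohol 14. This bond is preferred to C2–O1 because breaking or making it does not touch a stereocentre: the forward ring closure keeps the configuration of C2, so a threo open-chain compound gives the trans ring. The forward reaction is an intramolecular aryl C–O coupling onto the secondary benzylic hydroxyl. The primary hydroxyl must be blocked, since it is also vicinal to O4 and would close an isomeric six-membered ring.

Compound 14 is the monosilyl ether of diol 13, and the CH2OH carbon of 13 is the former carbonyl carbon of the acyl oxazolidinone 12. These two functional-group steps turn the aldol adduct into the cyclisation substrate and give back the auxiliary 5.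

The central cut is the C2–C3 bond of 12, an aldol bond between the aryloxyacetyl imide 7 (through its boron enolate 10) and the aldehyde 9. This bond is chosen because one reaction sets both stereocentres under control of a recoverable auxiliary and joins two fragments of similar size. The adduct holds every heavy atom of the benzodioxane core with the regiochemistry of ring A already fixed: bromine at the future C8a and methoxy beside O4. The forward reaction must give the syn adduct on one enolate face.

The imide 7 comes from the acid 4 and the auxiliary 5 by N-acylation. The acid 4 comes from 5-bromovanillin 1 by O-alkylation (2), acetalisation (3) and saponification. The phenol is alkylated before the aldehyde is masked, because an acetal of a free para-hydroxybenzaldehyde is too labile to carry.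

The aldehyde 9 comes from 5-hydroxyvanillin 8 by protection of both phenols.

## Alternatives that were turned down

Alternative 1: The O1–C2 bond is cut, so that C2 is a benzylic CH2 group in the open-chain bisphenol A1 and only C3 is a stereocentre.
- Forward key step: anodic oxidation of A1 in buffered acetonitrile. Two-electron oxidation of the 4-hydroxyaryl ring with loss of a benzylic proton gives a para-quinone methide, and the C8a hydroxyl adds to the methide carbon to close the dioxane and give A2.
- For it: only one stereocentre has to be made beforehand. The closure is biased toward trans, both kinetically and because it is reversible. No halogen or transition metal is needed, and A2 is two steps from the target.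
- Against it: A1 holds two phenols, and the one to be oxidised is a pyrogallol-type ring. Ring attack by nucleophiles, aryl coupling and tautomerisation of the quinone methide to an enol ether (C3 carries a hydrogen) compete with the wanted path. A2 keeps the same oxidisable phenol and now has an activated benzylic C–H, so over-oxidation is built in. The trans selectivity rests on 1,2-induction from a single CH2OH group.
- Comparison: Alternative 1 is stronger on protecting-group economy and on the length of the end game. The chosen route offers in its place a closed transition state whose stereochemical outcome is predictable, and a ring closure that touches neither stereocentre.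

Alternative 2: The O1–C8a bond is cut, as in the ring closure of the chosen route, but C8a is a C–H in the precursor A3 and the bromine sits at C8.
- Forward key step: a hindered lithium amide removes the hydroxyl proton and the ring proton between O4 and bromine. Loss of bromide gives the C8a–C8 aryne, and the tethered alkoxide adds at C8a to give A4.
- For it: no transition metal is needed, the reaction is fast at low temperature, and C2 keeps its configuration. It does not depend on activation of an electron-rich C–Br bond by a catalyst, which is the weak point of the copper closure.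
- Against it: an aryne next to an alkoxy group is attacked preferentially at the carbon remote from oxygen (here C8), because the carbanion then forms beside the oxygen. The tether demands attack at C8a, so ring size and electronic bias oppose each other, and capture by the amide base can compete. The strong base can also move the silyl group to the alkoxide. The regioisomeric bromide needed for ring A is less accessible than 1, and the benzyl ethers require a hydrogenolysis that must be placed before the enal.
- Comparison: Alternative 2 is equal on step count and stronger on speed. The chosen route substitutes at the carbon that carries the halogen, so the regiochemistry of closure is not in question, and it uses only carbonate as base.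

Alternative 3: The bond between C3 and the hydroxymethyl carbon is cut together with C2–H, which leads to the planar 2-aryl-1,4-benzodioxine A5.
- Forward key step: a rhodium catalyst with a chiral bisphosphite or bisdiazaphospholane ligand under syngas adds hydrogen to C2 and a formyl group to C3 on the same face. This gives the trans aldehyde A6, which is (2R,3S) by the CIP rules and has the same spatial arrangement as 17.
- For it: chirality is catalytic, the step is atom-economic, both centres and the trans relationship come from one syn addition, and no late ring closure is needed.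
- Against it: the alkene is trisubstituted, aryl-conjugated and oxygenated at both carbons, a class for which neither rate nor enantioselectivity of hydroformylation is established, and hydrogenation competes. A6 is an alpha-aryloxy aldehyde that can epimerise at C3 or lose the C2 aryloxide by beta-elimination. Making A5 with the correct placement of the two oxygens relative to the methoxy group restates the regiochemical problem of the target. The ester of A6 needs two redox steps to reach the aldehyde.
- Comparison: Alternative 3 is stronger on atom and catalyst economy. The chosen route offers a stoichiometric but recoverable controller with a well-understood selectivity model, and it fixes the regiochemistry of ring A in the first step.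

Key step: step 6

Remark on the chemistry: the ring positions O1, C2 (aryl), C3 (CH2OH), O4, C4a, C5 (OMe), C6, C7 (side chain), C8, C8a are used throughout, and the names of 15, 16 and 17 use these locants. Compounds 1, 5 and 8 are taken as commercial.

## Route

Step 1
Reactants: 1 5-bromovanillin (3-bromo-4-hydroxy-5-methoxybenzaldehyde)
Product: 2 ethyl 2-(2-bromo-4-formyl-6-methoxyphenoxy)acetate
Conditions: BrCH2CO2Et (1.2 equiv), K2CO3 (1.5 equiv), DMF, 60 °C
Reagents that add atoms: ethyl bromoacetate, BrCC(=O)OCC
Why: Williamson ether synthesis; deprotonated 1 (acidified by the para formyl and ortho bromo groups) displaces bromide from the reactive alpha-halo ester by SN2. Alkylating before acetalisation avoids the labile acetal of a free para-hydroxybenzaldehyde.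

Step 2
Reactants: 2 ethyl 2-(2-bromo-4-formyl-6-methoxyphenoxy)acetate
Product: 3 ethyl 2-[2-bromo-4-(1,3-dioxolan-2-yl)-6-methoxyphenoxy]acetate
Conditions: HOCH2CH2OH (3 equiv), p-TsOH·H2O (5 mol%), toluene, reflux, Dean–Stark
Reagents that add atoms: ethylene glycol, OCCO
Why: Acid-catalysed acetalisation driven by azeotropic removal of water; the dioxolane keeps the ring-A carbonyl out of the later enolate chemistry and tolerates base, hydride and hot carbonate. Partial ester exchange with the glycol would be harmless, since step 3 hydrolyses the ester.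

Step 3
Reactants: 3 ethyl 2-[2-bromo-4-(1,3-dioxolan-2-yl)-6-methoxyphenoxy]acetate
Product: 4 2-[2-bromo-4-(1,3-dioxolan-2-yl)-6-methoxyphenoxy]acetic acid
Conditions: LiOH·H2O (1.5 equiv), THF/H2O, 0 °C → rt; then 1 M HCl to pH 4–5, 0 °C, rapid extraction
Reagents that add atoms: lithium hydroxide, [Li+].[OH-]
Why: Ester saponification by acyl–oxygen cleavage, to which the acetal and the aryl bromide are inert. Acidifying only to pH 4–5 in the cold should keep the acetal intact; the acid is used at once.

Step 4
Reactants: 4 2-[2-bromo-4-(1,3-dioxolan-2-yl)-6-methoxyphenoxy]acetic acid; 5 (S)-4-benzyloxazolidin-2-one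
Product: 7 (S)-4-benzyl-3-{2-[2-bromo-4-(1,3-dioxolan-2-yl)-6-methoxyphenoxy]acetyl}oxazolidin-2-one, via mixed pivalic anhydride 6 (not isolated)
Conditions: PivCl (1.1 equiv), Et3N (2.5 equiv), THF, −20 °C; then LiCl (1.1 equiv), 5 (1.0 equiv), −20 °C → rt
Reagents that add atoms: none
Why: N-acylation of the oxazolidinone through a mixed anhydride (pivaloyl chloride/LiCl method); 5 attacks the less hindered and more electrophilic aryloxyacetyl carbonyl of 6. The amine-buffered medium spares the acetal, which an acid chloride preparation would not.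

Step 5
Reactants: 8 5-hydroxyvanillin (3,4-dihydroxy-5-methoxybenzaldehyde)
Product: 9 3-methoxy-4,5-bis(methoxymethoxy)benzaldehyde
Conditions: MOMCl (3 equiv), iPr2NEt (4 equiv), CH2Cl2, 0 °C → rt
Reagents that add atoms: chloromethyl methyl ether, COCCl
Why: Double O-alkylation of the catechol (phenol protection as MOM ethers). The MOM ethers should survive the boron aldol, hydride and hot carbonate, and leave in the same acid treatment as the acetal and the silyl ether.

Step 6
Reactants: 7 (S)-4-benzyl-3-{2-[2-bromo-4-(1,3-dioxolan-2-yl)-6-methoxyphenoxy]acetyl}oxazolidin-2-one; 9 3-methoxy-4,5-bis(methoxymethoxy)benzaldehyde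
Product: 12 (S)-4-benzyl-3-{(2S,3R)-2-[2-bromo-4-(1,3-dioxolan-2-yl)-6-methoxyphenoxy]-3-hydroxy-3-[3-methoxy-4,5-bis(methoxymethoxy)phenyl]propanoyl}oxazolidin-2-one, via Z-dibutylboron enolate 10 (not isolated), via dibutylboron aldolate 11 (not isolated)
Conditions: Bu2BOTf (1.1 equiv), iPr2NEt (1.3 equiv), CH2Cl2, −78 → 0 °C; 9 (1.2 equiv), −78 → 0 °C; pH 7 phosphate buffer, MeOH, 30% H2O2, 0 °C
Reagents that add atoms: none
Why: Soft enolisation: Bu2BOTf activates the imide carbonyl and iPr2NEt removes a proton from the OCH2 group, the only acidic position, to give the Z boron enolate 10, the geometry in which the aryloxy group avoids the oxazolidinone ring. Aldehyde 9 binds to boron and the C–C bond forms through a closed six-membered chair (Zimmerman–Traxler) transition state leading to aldolate 11; boron has no further free site, so the auxiliary carbonyl is not chelated, turns away from the enolate oxygen, and its benzyl group screens one enolate face. The closest known reaction type is the Evans syn aldol of alkoxyacetyl (glycolate) oxazolidinones with aromatic aldehydes. No ring is closed; the step forms the future C2–C3 bond. The configuration of the aryloxy-bearing carbon (future C3) is controlled by the (S)-benzyl group of the auxiliary through the choice of enolate face, and that of the carbinol carbon (future C2) by the Z enolate geometry, which places the aryl group of 9 equatorial in the chair and gives the syn (threo) pair, (2S,3R) in the acyl chain. The step needs syn over anti and one enolate face over the other, and both follow from the Z enolate and the non-chelated auxiliary. Chemoselectivity rests on three points: 9 cannot enolise, the ring-A carbonyl is masked, and the excess of amine leaves no free boron triflate to attack the acetal or the MOM ethers. Buffered H2O2 cleaves the B–O and B–C bonds of 11 without retro-aldol.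

Step 7
Reactants: 12 (S)-4-benzyl-3-{(2S,3R)-2-[2-bromo-4-(1,3-dioxolan-2-yl)-6-methoxyphenoxy]-3-hydroxy-3-[3-methoxy-4,5-bis(methoxymethoxy)phenyl]propanoyl}oxazolidin-2-one
Product: 13 (1R,2R)-2-[2-bromo-4-(1,3-dioxolan-2-yl)-6-methoxyphenoxy]-1-[3-methoxy-4,5-bis(methoxymethoxy)phenyl]propane-1,3-diol
Conditions: LiBH4 (2 equiv), MeOH (2 equiv), THF, 0 °C; aq. NH4Cl
Reagents that add atoms: none
Why: Reductive cleavage of the N-acyl oxazolidinone: hydride adds to the exocyclic carbonyl activated by lithium, the acyl carbon ends as CH2OH and auxiliary 5 is released for recovery. No stereocentre is touched; the descriptor of the aryloxy carbon changes from S to R only because the CIP ranking of its neighbours changes.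

Step 8
Reactants: 13 (1R,2R)-2-[2-bromo-4-(1,3-dioxolan-2-yl)-6-methoxyphenoxy]-1-[3-methoxy-4,5-bis(methoxymethoxy)phenyl]propane-1,3-diol
Product: 14 (1R,2R)-2-[2-bromo-4-(1,3-dioxolan-2-yl)-6-methoxyphenoxy]-1-[3-methoxy-4,5-bis(methoxymethoxy)phenyl]-3-[(triisopropylsilyl)oxy]propan-1-ol
Conditions: TIPSCl (1.1 equiv), imidazole (2.5 equiv), CH2Cl2, 0 °C → rt
Reagents that add atoms: chlorotriisopropylsilane, CC(C)[Si](Cl)(C(C)C)C(C)C
Why: Selective silylation of the primary hydroxyl by steric differentiation from the hindered benzylic secondary alcohol. The primary oxygen must be blocked because it is also vicinal to O4 and would close the isomeric dioxane in step 9; the bulky triisopropylsilyl group is chosen because it resists 1,3-migration under carbonate.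

Step 9
Reactants: 14 (1R,2R)-2-[2-bromo-4-(1,3-dioxolan-2-yl)-6-methoxyphenoxy]-1-[3-methoxy-4,5-bis(methoxymethoxy)phenyl]-3-[(triisopropylsilyl)oxy]propan-1-ol
Product: 15 {[(2R,3R)-7-(1,3-dioxolan-2-yl)-5-methoxy-2-[3-methoxy-4,5-bis(methoxymethoxy)phenyl]-2,3-dihydro-1,4-benzodioxin-3-yl]methoxy}triisopropylsilane
Conditions: CuI (20 mol%), 1,10-phenanthroline (40 mol%), Cs2CO3 (2 equiv), toluene, 110 °C, argon
Reagents that add atoms: none
Why: Ullmann-type copper-catalysed intramolecular O-arylation: the deprotonated benzylic hydroxyl of 14 replaces bromide at C8a through an aryl–copper intermediate and closes the six-membered dioxane. The bond formed is O1–C8a and no bond to C2 or C3 is broken, so both configurations are retained and the threo open-chain compound should give the trans ring.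

Step 10
Reactants: 15 {[(2R,3R)-7-(1,3-dioxolan-2-yl)-5-methoxy-2-[3-methoxy-4,5-bis(methoxymethoxy)phenyl]-2,3-dihydro-1,4-benzodioxin-3-yl]methoxy}triisopropylsilane
Product: 16 (2R,3R)-2-(3,4-dihydroxy-5-methoxyphenyl)-3-(hydroxymethyl)-5-methoxy-2,3-dihydro-1,4-benzodioxine-7-carbaldehyde
Conditions: HCl (3 M aq)/MeOH/THF (1:2:2), 45 °C
Reagents that add atoms: water, O
Why: Acid-catalysed hydrolysis and transacetalisation remove the dioxolane, both MOM ethers and the silyl ether in one operation; methanol carries the formaldehyde unit away as its dimethyl acetal, so it should not re-attack the electron-rich rings. Any acid-induced ionisation of the benzylic C2–O1 bond can only re-close toward the more stable trans isomer that is wanted.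

Step 11
Reactants: 16 (2R,3R)-2-(3,4-dihydroxy-5-methoxyphenyl)-3-(hydroxymethyl)-5-methoxy-2,3-dihydro-1,4-benzodioxine-7-carbaldehyde
Product: 17 (E)-3-[(2R,3R)-2-(3,4-dihydroxy-5-methoxyphenyl)-3-(hydroxymethyl)-5-methoxy-2,3-dihydro-1,4-benzodioxin-7-yl]prop-2-enal
Conditions: Ph3P=CHCHO (1.2 equiv), THF, 65 °C, argon
Reagents that add atoms: (triphenylphosphoranylidene)acetaldehyde, O=CC=P(c1ccccc1)(c1ccccc1)c1ccccc1
Why: Wittig olefination with a stabilised ylide, which should give the E enal. The aldehyde sits on ring A, which has no free phenol, so it is not deactivated by phenoxide formation, and the weakly basic ylide tolerates the catechol and the primary alcohol.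

## Compound list

1 | 5-bromovanillin (3-bromo-4-hydroxy-5-methoxybenzaldehyde) | COc1cc(C=O)cc(Br)c1O | starting material
2 | ethyl 2-(2-bromo-4-formyl-6-methoxyphenoxy)acetate | CCOC(=O)COc1c(Br)cc(C=O)cc1OC | intermediate
3 | ethyl 2-[2-bromo-4-(1,3-dioxolan-2-yl)-6-methoxyphenoxy]acetate | CCOC(=O)COc1c(Br)cc(C2OCCO2)cc1OC | intermediate
4 | 2-[2-bromo-4-(1,3-dioxolan-2-yl)-6-methoxyphenoxy]acetic acid | OC(=O)COc1c(Br)cc(C2OCCO2)cc1OC | intermediate
5 | (S)-4-benzyloxazolidin-2-one | O=C1OC[C@H](Cc2ccccc2)N1 | starting material
6 | 2-[2-bromo-4-(1,3-dioxolan-2-yl)-6-methoxyphenoxy]acetic pivalic anhydride | CC(C)(C)C(=O)OC(=O)COc1c(Br)cc(C2OCCO2)cc1OC | intermediate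
7 | (S)-4-benzyl-3-{2-[2-bromo-4-(1,3-dioxolan-2-yl)-6-methoxyphenoxy]acetyl}oxazolidin-2-one | COc1cc(C2OCCO2)cc(Br)c1OCC(=O)N1C(=O)OC[C@@H]1Cc1ccccc1 | intermediate
8 | 5-hydroxyvanillin (3,4-dihydroxy-5-methoxybenzaldehyde) | COc1cc(C=O)cc(O)c1O | starting material
9 | 3-methoxy-4,5-bis(methoxymethoxy)benzaldehyde | COCOc1cc(C=O)cc(OC)c1OCOC | intermediate
10 | (S)-4-benzyl-3-{(Z)-2-[2-bromo-4-(1,3-dioxolan-2-yl)-6-methoxyphenoxy]-1-[(dibutylboranyl)oxy]ethenyl}oxazolidin-2-one | CCCCB(CCCC)O/C(=C\Oc1c(Br)cc(C2OCCO2)cc1OC)N1C(=O)OC[C@@H]1Cc1ccccc1 | intermediate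
11 | (S)-4-benzyl-3-{(2S,3R)-2-[2-bromo-4-(1,3-dioxolan-2-yl)-6-methoxyphenoxy]-3-[(dibutylboranyl)oxy]-3-[3-methoxy-4,5-bis(methoxymethoxy)phenyl]propanoyl}oxazolidin-2-one | COc1cc(C2OCCO2)cc(Br)c1O[C@H](C(=O)N1C(=O)OC[C@@H]1Cc1ccccc1)[C@H](OB(CCCC)CCCC)c1cc(OC)c(OCOC)c(OCOC)c1 | intermediate
12 | (S)-4-benzyl-3-{(2S,3R)-2-[2-bromo-4-(1,3-dioxolan-2-yl)-6-methoxyphenoxy]-3-hydroxy-3-[3-methoxy-4,5-bis(methoxymethoxy)phenyl]propanoyl}oxazolidin-2-one | COc1cc(C2OCCO2)cc(Br)c1O[C@H](C(=O)N1C(=O)OC[C@@H]1Cc1ccccc1)[C@H](O)c1cc(OC)c(OCOC)c(OCOC)c1 | intermediate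
13 | (1R,2R)-2-[2-bromo-4-(1,3-dioxolan-2-yl)-6-methoxyphenoxy]-1-[3-methoxy-4,5-bis(methoxymethoxy)phenyl]propane-1,3-diol | COc1cc(C2OCCO2)cc(Br)c1O[C@H](CO)[C@H](O)c1cc(OC)c(OCOC)c(OCOC)c1 | intermediate
14 | (1R,2R)-2-[2-bromo-4-(1,3-dioxolan-2-yl)-6-methoxyphenoxy]-1-[3-methoxy-4,5-bis(methoxymethoxy)phenyl]-3-[(triisopropylsilyl)oxy]propan-1-ol | COc1cc(C2OCCO2)cc(Br)c1O[C@H](CO[Si](C(C)C)(C(C)C)C(C)C)[C@H](O)c1cc(OC)c(OCOC)c(OCOC)c1 | intermediate
15 | {[(2R,3R)-7-(1,3-dioxolan-2-yl)-5-methoxy-2-[3-methoxy-4,5-bis(methoxymethoxy)phenyl]-2,3-dihydro-1,4-benzodioxin-3-yl]methoxy}triisopropylsilane | COc1cc([C@H]2Oc3cc(C4OCCO4)cc(OC)c3O[C@@H]2CO[Si](C(C)C)(C(C)C)C(C)C)cc(OCOC)c1OCOC | intermediate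
16 | (2R,3R)-2-(3,4-dihydroxy-5-methoxyphenyl)-3-(hydroxymethyl)-5-methoxy-2,3-dihydro-1,4-benzodioxine-7-carbaldehyde | COc1cc([C@H]2Oc3cc(C=O)cc(OC)c3O[C@@H]2CO)cc(O)c1O | intermediate
17 | (E)-3-[(2R,3R)-2-(3,4-dihydroxy-5-methoxyphenyl)-3-(hydroxymethyl)-5-methoxy-2,3-dihydro-1,4-benzodioxin-7-yl]prop-2-enal | COc1cc([C@H]2Oc3cc(/C=C/C=O)cc(OC)c3O[C@@H]2CO)cc(O)c1O | target

## Step count and least certain steps

Total step count: 11 (steps 1–4 to imide 7, step 5 to aldehyde 9, steps 6–11 to 17).
Longest linear sequence: 10 steps (1–4 and 6–11, from 1).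

Step 6 (key step).
- What may go wrong: soft enolisation of the hindered, weakly Lewis-basic aryloxyacetyl imide may be slow or incomplete. That would leave free boron triflate, which can open the dioxolane. Addition to the electron-rich aldehyde may also be slow, and raising the temperature would erode the syn/anti selectivity. Retro-aldol during work-up is a second way to lose material.
- Fallback: the two stereocentres are set by reduction instead of by C–C bond formation, without a boron Lewis acid. It sets out from ester 3 and aldehyde 9. Ester 3 is deprotonated with LiN(iPr)2 (THF, −78 °C) and added to 9 to give ethyl 2-[2-bromo-4-(1,3-dioxolan-2-yl)-6-methoxyphenoxy]-3-hydroxy-3-[3-methoxy-4,5-bis(methoxymethoxy)phenyl]propanoate F1 as a racemic mixture of diastereomers. Dess–Martin oxidation (NaHCO3, CH2Cl2) converts it into ethyl 2-[2-bromo-4-(1,3-dioxolan-2-yl)-6-methoxyphenoxy]-3-[3-methoxy-4,5-bis(methoxymethoxy)phenyl]-3-oxopropanoate F2, whose alpha centre equilibrates rapidly. Asymmetric transfer hydrogenation with dynamic kinetic resolution (RuCl[(S,S)-TsDPEN](p-cymene), HCO2H/Et3N, CH2Cl2, 30 °C) is a known way from alpha-alkoxy beta-keto esters to syn alpha-alkoxy beta-hydroxy esters. By the usual aryl ketone model the (S,S) catalyst is the one expected to deliver the 3R carbinol, so the step should give ethyl (2S,3R)-2-[2-bromo-4-(1,3-dioxolan-2-yl)-6-methoxyphenoxy]-3-hydroxy-3-[3-methoxy-4,5-bis(methoxymethoxy)phenyl]propanoate F3. LiBH4 (THF, 0 °C → rt) reduces the ester, and the route is rejoined at diol 13.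

Step 9.
- What may go wrong: activation of the C–Br bond of an electron-rich arene by copper may be slow. Hydrodebromination, oxidation of the benzylic alcohol and base-induced 1,3-silyl migration (which would let the primary oxygen close the isomeric dioxane) could then gain ground.
- Fallback: the ring is closed at the other end of O1, by forming the C2–O1 bond under thermodynamic control. It sets out from 14. Miyaura borylation (B2pin2, Pd(dppf)Cl2, KOAc, dioxane, 90 °C) gives (1R,2R)-2-[4-(1,3-dioxolan-2-yl)-2-methoxy-6-(4,4,5,5-tetramethyl-1,3,2-dioxaborolan-2-yl)phenoxy]-1-[3-methoxy-4,5-bis(methoxymethoxy)phenyl]-3-[(triisopropylsilyl)oxy]propan-1-ol F4. Oxidation (NaBO3·4H2O, THF/H2O, rt) gives the phenol (1R,2R)-2-[4-(1,3-dioxolan-2-yl)-2-hydroxy-6-methoxyphenoxy]-1-[3-methoxy-4,5-bis(methoxymethoxy)phenyl]-3-[(triisopropylsilyl)oxy]propan-1-ol F5. Acid (CF3CO2H, CH2Cl2, 0 °C; then the conditions of step 10) ionises the benzylic alcohol, whose cation is stabilised by the para oxygen of ring B. The new phenol oxygen closes the dioxane on C2 reversibly, which favours the trans isomer dictated by the untouched C3. The same treatment removes the acetal, the MOM groups and the silyl ether, so the route is rejoined at 16.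

Step 11.
- What may go wrong: the product enal may react with a second equivalent of ylide (vinylogous homologation). Conversion of a polar, hydrogen-bonding substrate may be slow, and the catechol may be lost by oxidation at reflux.
- Fallback: the chain is built stepwise on protected material through an ester, which cannot over-react. It sets out from 15. Selective acetal hydrolysis (PPTS, acetone/H2O, 50 °C) gives (2R,3R)-5-methoxy-2-[3-methoxy-4,5-bis(methoxymethoxy)phenyl]-3-{[(triisopropylsilyl)oxy]methyl}-2,3-dihydro-1,4-benzodioxine-7-carbaldehyde F6. Horner–Wadsworth–Emmons reaction ((EtO)2P(O)CH2CO2Et, NaH, THF, 0 °C → rt) gives ethyl (E)-3-[(2R,3R)-5-methoxy-2-[3-methoxy-4,5-bis(methoxymethoxy)phenyl]-3-{[(triisopropylsilyl)oxy]methyl}-2,3-dihydro-1,4-benzodioxin-7-yl]prop-2-enoate F7. Reduction (iBu2AlH, CH2Cl2, −78 °C) gives (E)-3-[(2R,3R)-5-methoxy-2-[3-methoxy-4,5-bis(methoxymethoxy)phenyl]-3-{[(triisopropylsilyl)oxy]methyl}-2,3-dihydro-1,4-benzodioxin-7-yl]prop-2-en-1-ol F8. Allylic oxidation (MnO2, CH2Cl2, rt), carried out while the catechol is still protected, gives (E)-3-[(2R,3R)-5-methoxy-2-[3-methoxy-4,5-bis(methoxymethoxy)phenyl]-3-{[(triisopropylsilyl)oxy]methyl}-2,3-dihydro-1,4-benzodioxin-7-yl]prop-2-enal F9. Aqueous acid (HCl (2 M aq)/THF, 40 °C) then removes the MOM and silyl groups, and the route is rejoined at 17.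

## Further compounds

F1 | step 6 | ethyl 2-[2-bromo-4-(1,3-dioxolan-2-yl)-6-methoxyphenoxy]-3-hydroxy-3-[3-methoxy-4,5-bis(methoxymethoxy)phenyl]propanoate (racemic, mixture of diastereomers) | CCOC(=O)C(Oc1c(Br)cc(C2OCCO2)cc1OC)C(O)c1cc(OC)c(OCOC)c(OCOC)c1
F2 | step 6 | ethyl 2-[2-bromo-4-(1,3-dioxolan-2-yl)-6-methoxyphenoxy]-3-[3-methoxy-4,5-bis(methoxymethoxy)phenyl]-3-oxopropanoate (racemic) | CCOC(=O)C(Oc1c(Br)cc(C2OCCO2)cc1OC)C(=O)c1cc(OC)c(OCOC)c(OCOC)c1
F3 | step 6 | ethyl (2S,3R)-2-[2-bromo-4-(1,3-dioxolan-2-yl)-6-methoxyphenoxy]-3-hydroxy-3-[3-methoxy-4,5-bis(methoxymethoxy)phenyl]propanoate | CCOC(=O)[C@@H](Oc1c(Br)cc(C2OCCO2)cc1OC)[C@H](O)c1cc(OC)c(OCOC)c(OCOC)c1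
F4 | step 9 | (1R,2R)-2-[4-(1,3-dioxolan-2-yl)-2-methoxy-6-(4,4,5,5-tetramethyl-1,3,2-dioxaborolan-2-yl)phenoxy]-1-[3-methoxy-4,5-bis(methoxymethoxy)phenyl]-3-[(triisopropylsilyl)oxy]propan-1-ol | COc1cc(C2OCCO2)cc(B3OC(C)(C)C(C)(C)O3)c1O[C@H](CO[Si](C(C)C)(C(C)C)C(C)C)[C@H](O)c1cc(OC)c(OCOC)c(OCOC)c1
F5 | step 9 | (1R,2R)-2-[4-(1,3-dioxolan-2-yl)-2-hydroxy-6-methoxyphenoxy]-1-[3-methoxy-4,5-bis(methoxymethoxy)phenyl]-3-[(triisopropylsilyl)oxy]propan-1-ol | COc1cc(C2OCCO2)cc(O)c1O[C@H](CO[Si](C(C)C)(C(C)C)C(C)C)[C@H](O)c1cc(OC)c(OCOC)c(OCOC)c1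
F6 | step 11 | (2R,3R)-5-methoxy-2-[3-methoxy-4,5-bis(methoxymethoxy)phenyl]-3-{[(triisopropylsilyl)oxy]methyl}-2,3-dihydro-1,4-benzodioxine-7-carbaldehyde | COc1cc([C@H]2Oc3cc(C=O)cc(OC)c3O[C@@H]2CO[Si](C(C)C)(C(C)C)C(C)C)cc(OCOC)c1OCOC
F7 | step 11 | ethyl (E)-3-[(2R,3R)-5-methoxy-2-[3-methoxy-4,5-bis(methoxymethoxy)phenyl]-3-{[(triisopropylsilyl)oxy]methyl}-2,3-dihydro-1,4-benzodioxin-7-yl]prop-2-enoate | COc1cc([C@H]2Oc3cc(/C=C/C(=O)OCC)cc(OC)c3O[C@@H]2CO[Si](C(C)C)(C(C)C)C(C)C)cc(OCOC)c1OCOC
F8 | step 11 | (E)-3-[(2R,3R)-5-methoxy-2-[3-methoxy-4,5-bis(methoxymethoxy)phenyl]-3-{[(triisopropylsilyl)oxy]methyl}-2,3-dihydro-1,4-benzodioxin-7-yl]prop-2-en-1-ol | COc1cc([C@H]2Oc3cc(/C=C/CO)cc(OC)c3O[C@@H]2CO[Si](C(C)C)(C(C)C)C(C)C)cc(OCOC)c1OCOC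
F9 | step 11 | (E)-3-[(2R,3R)-5-methoxy-2-[3-methoxy-4,5-bis(methoxymethoxy)phenyl]-3-{[(triisopropylsilyl)oxy]methyl}-2,3-dihydro-1,4-benzodioxin-7-yl]prop-2-enal | COc1cc([C@H]2Oc3cc(/C=C/C=O)cc(OC)c3O[C@@H]2CO[Si](C(C)C)(C(C)C)C(C)C)cc(OCOC)c1OCOC
A1 | alternative 1 | (S)-3-hydroxy-4-({1-hydroxy-3-[4-hydroxy-3-methoxy-5-(methoxymethoxy)phenyl]propan-2-yl}oxy)-5-methoxybenzaldehyde | O=Cc1cc(O)c(O[C@@H](Cc2cc(OC)c(O)c(OCOC)c2)CO)c(OC)c1
A2 | alternative 1 | (2R,3R)-2-[4-hydroxy-3-methoxy-5-(methoxymethoxy)phenyl]-3-(hydroxymethyl)-5-methoxy-2,3-dihydro-1,4-benzodioxine-7-carbaldehyde | COc1cc([C@H]2Oc3cc(C=O)cc(OC)c3O[C@@H]2CO)cc(OCOC)c1O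
A3 | alternative 2 | (1R,2R)-1-[3,4-bis(benzyloxy)-5-methoxyphenyl]-2-[5-bromo-4-(1,3-dioxolan-2-yl)-2-methoxyphenoxy]-3-[(tert-butyldimethylsilyl)oxy]propan-1-ol | COc1cc(C2OCCO2)c(Br)cc1O[C@H](CO[Si](C)(C)C(C)(C)C)[C@H](O)c1cc(OC)c(OCc2ccccc2)c(OCc2ccccc2)c1
A4 | alternative 2 | {[(2R,3R)-2-[3,4-bis(benzyloxy)-5-methoxyphenyl]-7-(1,3-dioxolan-2-yl)-5-methoxy-2,3-dihydro-1,4-benzodioxin-3-yl]methoxy}(tert-butyl)dimethylsilane | COc1cc([C@H]2Oc3cc(C4OCCO4)cc(OC)c3O[C@@H]2CO[Si](C)(C)C(C)(C)C)cc(OCc2ccccc2)c1OCc1ccccc1
A5 | alternative 3 | methyl 2-[3,4-bis(benzyloxy)-5-methoxyphenyl]-5-methoxy-1,4-benzodioxine-7-carboxylate | COC(=O)c1cc(OC)c2OC=C(c3cc(OC)c(OCc4ccccc4)c(OCc4ccccc4)c3)Oc2c1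
A6 | alternative 3 | methyl (2R,3S)-2-[3,4-bis(benzyloxy)-5-methoxyphenyl]-3-formyl-5-methoxy-2,3-dihydro-1,4-benzodioxine-7-carboxylate | COC(=O)c1cc(OC)c2O[C@H](C=O)[C@@H](c3cc(OC)c(OCc4ccccc4)c(OCc4ccccc4)c3)Oc2c1
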